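The three stereocentres of the target are all (R).

1. Retrosynthesis: the five hydroxyl groups are masked as benzyl ethers. The ester C–O bond between the resorcylate carboxyl and the central butanoate carbinol is then cut (Mitsunobu, inversion) to give keto acid 7 and hydroxy ester 14. Ester 14 is cut into arylpropanol 12 and an acetoacetyl unit.
2. Enabling feature: in the resorcylate ring, the ester carbonyl on C1 and the ketone two atoms out from C6 (C6–CH2–C=O) are together the ring-opened form of a 6,8-dioxygenated 3-alkylisocoumarin. C6 is the only unsubstituted position ortho to the carboxyl of a 2,4-dioxygenated benzoic acid, so the aryl C6–CH2 bond is cut back to benzoic acid 3 and keto sulfoxonium ylide 6.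
3. Forward: the rhodium-catalysed C–H annulation closes the pyranone ring of isocoumarin 8, the only ring made. Hydroxide reopens it to 7, Mitsunobu esterification joins 7 to 14, and one hydrogenolysis frees all five hydroxyl groups.
4. Stereochemistry: the side-chain carbinol comes from methyl (R)-3-hydroxybutanoate and the arylpropanol centre from (R)-propylene oxide. The central carbinol is set as (S) by Noyori hydrogenation with the (S)-BINAP ligand and inverted to (R) in the Mitsunobu step.

Key step: step 5

Assumption: 1,3-bis(benzyloxy)-5-bromobenzene is taken as a purchased material, and the side-chain carbinol is carried as a benzyl ether so that the final hydrogenolysis is the only deprotection.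

Step 1
Reactants: 1 2,4-dihydroxybenzoic acid
Product: 2 benzyl 2,4-bis(benzyloxy)benzoate
Conditions: BnBr (3.5 equiv), K2CO3, DMF, 70 °C
Reagents that add atoms: benzyl bromide, BrCc1ccccc1
Why: Williamson O-alkylation (SN2) of the carboxylate and both phenoxides should go to completion with excess benzyl bromide and heat, the hydrogen-bonded 2-hydroxyl reacting last.

Step 2
Reactants: 2 benzyl 2,4-bis(benzyloxy)benzoate
Product: 3 2,4-bis(benzyloxy)benzoic acid
Conditions: KOH, THF/MeOH/H2O, 65 °C; then 1 M HCl
Reagents that add atoms: potassium hydroxide, [K+].[OH-]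
Why: Saponification by acyl–oxygen cleavage removes only the benzyl ester, because aryl benzyl ethers are inert to hydroxide.

Step 3
Reactants: 4 methyl (R)-3-hydroxybutanoate
Product: 5 methyl (R)-3-(benzyloxy)butanoate
Conditions: BnOC(=NH)CCl3 (1.3 equiv), TfOH (5 mol %), cyclohexane/CH2Cl2, 0 °C → rt
Reagents that add atoms: benzyl 2,2,2-trichloroacetimidate, N=C(OCc1ccccc1)C(Cl)(Cl)Cl
Why: Acid-catalysed benzyl transfer from the trichloroacetimidate (O-benzylation through a benzyl cation equivalent) avoids base, so the β-hydroxy ester should neither eliminate nor lose configuration, and the C–O bond at the stereocentre is not broken.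

Step 4
Reactants: 5 methyl (R)-3-(benzyloxy)butanoate
Product: 6 (R)-4-(benzyloxy)-1-[dimethyl(oxo)-λ6-sulfanylidene]pentan-2-one
Conditions: Me3S(O)I (3.2 equiv), KOtBu (3.0 equiv), THF, reflux; then 5, 0 °C → rt
Reagents that add atoms: trimethylsulfoxonium iodide, C[S+](C)(C)=O.[I-]
Why: Acylation of dimethylsulfoxonium methylide (the Corey–Chaykovsky ylide) by the methyl ester through addition–elimination gives the stabilised keto ylide once a second equivalent of ylide removes the acidic proton, and the ylide is too weak a base to enolise the ester, so the β-benzyloxy group and the stereocentre should stay intact.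

Step 5
Reactants: 3 2,4-bis(benzyloxy)benzoic acid; 6 (R)-4-(benzyloxy)-1-[dimethyl(oxo)-λ6-sulfanylidene]pentan-2-one (1.3 equiv)
Product: 8 6,8-bis(benzyloxy)-3-[(R)-2-(benzyloxy)propyl]-1H-isochromen-1-one, via keto acid 7 (not isolated)
Conditions: [Cp*RhCl2]2 (4 mol %), AgSbF6 (16 mol %), NaOAc (0.5 equiv), (CF3)2CHOH, 80 °C, N2
Reagents that add atoms: none
Why: The carboxylate of 3 binds the Cp*Rh fragment (trivalent rhodium) and concerted metalation–deprotonation at C6–H gives a five-membered rhodacycle; ylide 6 then binds through carbon, loses dimethyl sulfoxide to form a rhodium carbene, and migratory insertion into the Rh–aryl bond followed by protodemetalation forms the aryl C6–CH2 bond of keto acid 7 without any external oxidant. The closest known reaction type is the trivalent rhodium catalysed C–H/O–H annulation of benzoic acids with α-keto sulfoxonium ylides to 3-substituted isocoumarins. The one new ring, the pyranone, closes when the carboxyl oxygen adds to the ketone carbon in a 6-exo-trig mode and the resulting lactol loses water to the enol lactone. No stereocentre is formed, and the (R)-benzyloxy carbinol lies two carbons from the carbene carbon and is not touched. The step needs site selectivity, which the substrate secures because C6 is the only C–H ortho to the carboxylate (C2 carries a benzyloxy group), so neither a regioisomer nor a double alkylation can arise, and the ylide carbon fixes the ketone exactly two atoms from the ring.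

Step 6
Reactants: 8 6,8-bis(benzyloxy)-3-[(R)-2-(benzyloxy)propyl]-1H-isochromen-1-one
Product: 7 2,4-bis(benzyloxy)-6-[(R)-4-(benzyloxy)-2-oxopentyl]benzoic acid
Conditions: NaOH (1.2 equiv, 1 M aq.), THF, 0 °C → rt; then 1 M HCl to pH 4, 0 °C
Reagents that add atoms: sodium hydroxide, [Na+].[OH-]
Why: Hydroxide adds to the enol lactone carbonyl (acyl–oxygen cleavage as in a saponification) and the ring opens by loss of the conjugated enolate, which is protonated on carbon to the ketone, so a small excess of base at low temperature and cold, mild acidification should give the keto acid without β-elimination, re-closure or any change at the stereocentre.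

Step 7
Reactants: 9 1,3-bis(benzyloxy)-5-bromobenzene; 10 (R)-2-methyloxirane
Product: 12 (R)-1-[3,5-bis(benzyloxy)phenyl]propan-2-ol, via aryl Grignard reagent 11 (not isolated)
Conditions: Mg, THF, 50 °C; then CuI (10 mol %), 10, −30 → 0 °C; 1 M HCl quench
Reagents that add atoms: none
Why: Copper-catalysed SN2 opening of the epoxide by the aryl Grignard reagent occurs at the unsubstituted carbon, so the stereocentre of 10 is not a reacting centre and is carried unchanged into the (R)-carbinol.

Step 8
Reactants: 12 (R)-1-[3,5-bis(benzyloxy)phenyl]propan-2-ol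
Product: 13 (R)-1-[3,5-bis(benzyloxy)phenyl]propan-2-yl 3-oxobutanoate
Conditions: 2,2,6-trimethyl-4H-1,3-dioxin-4-one (1.3 equiv), toluene, 110 °C
Reagents that add atoms: 2,2,6-trimethyl-4H-1,3-dioxin-4-one, CC1=CC(=O)OC(C)(C)O1
Why: On heating the dioxinone undergoes retro-[4+2] loss of acetone to acetylketene, which the secondary alcohol traps as its acetoacetate (acetoacetylation) without touching the carbinol C–O bond.

Step 9
Reactants: 13 (R)-1-[3,5-bis(benzyloxy)phenyl]propan-2-yl 3-oxobutanoate
Product: 14 (R)-1-[3,5-bis(benzyloxy)phenyl]propan-2-yl (S)-3-hydroxybutanoate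
Conditions: [RuCl(p-cymene)((S)-BINAP)]Cl (1 mol %), H2 (50 atm), EtOH/CH2Cl2, 40 °C
Reagents that add atoms: none
Why: Noyori asymmetric hydrogenation reduces the chelated β-keto ester on divalent ruthenium, and the (S)-BINAP ligand directs hydride to the face that gives the (S)-3-hydroxybutanoate, as it does for simple acetoacetates, while the remote carbinol centre has no influence and this catalyst does not hydrogenolyse benzyl ethers.

Step 10
Reactants: 7 2,4-bis(benzyloxy)-6-[(R)-4-(benzyloxy)-2-oxopentyl]benzoic acid; 14 (R)-1-[3,5-bis(benzyloxy)phenyl]propan-2-yl (S)-3-hydroxybutanoate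
Product: 15 (R)-1-[3,5-bis(benzyloxy)phenyl]propan-2-yl (R)-3-({2,4-bis(benzyloxy)-6-[(R)-4-(benzyloxy)-2-oxopentyl]benzoyl}oxy)butanoate
Conditions: PPh3 (1.5 equiv), DIAD (1.5 equiv), toluene, 0 °C → rt
Reagents that add atoms: none
Why: In this Mitsunobu esterification the (S)-carbinol of 14 is activated as its alkoxyphosphonium and displaced by the carboxylate of 7 in an SN2 step with inversion, which sets the (R)-configured central ester, and the hindered, doubly ortho-substituted carboxyl serves only as a nucleophile and so needs no activation that would close it back onto the ketone.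

Step 11
Reactants: 15 (R)-1-[3,5-bis(benzyloxy)phenyl]propan-2-yl (R)-3-({2,4-bis(benzyloxy)-6-[(R)-4-(benzyloxy)-2-oxopentyl]benzoyl}oxy)butanoate
Product: 16 hansforester K
Conditions: H2 (1 atm), Pd/C (10 wt %), EtOAc/THF, rt
Reagents that add atoms: none
Why: Catalytic hydrogenolysis should cleave the four aryl benzyl ethers and the secondary alkyl benzyl ether, while the three esters (none on a benzylic carbon), the non-conjugated ketone and the three stereocentres are inert under these neutral conditions.

Compound list
1 | 2,4-dihydroxybenzoic acid | O=C(O)c1ccc(O)cc1O | starting material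
2 | benzyl 2,4-bis(benzyloxy)benzoate | O=C(OCc1ccccc1)c1ccc(OCc2ccccc2)cc1OCc1ccccc1 | intermediate
3 | 2,4-bis(benzyloxy)benzoic acid | O=C(O)c1ccc(OCc2ccccc2)cc1OCc1ccccc1 | intermediate
4 | methyl (R)-3-hydroxybutanoate | C[C@@H](O)CC(=O)OC | starting material
5 | methyl (R)-3-(benzyloxy)butanoate | C[C@@H](OCc1ccccc1)CC(=O)OC | intermediate
6 | (R)-4-(benzyloxy)-1-[dimethyl(oxo)-λ6-sulfanylidene]pentan-2-one | C[C@@H](OCc1ccccc1)CC(=O)C=S(C)(C)=O | intermediate
7 | 2,4-bis(benzyloxy)-6-[(R)-4-(benzyloxy)-2-oxopentyl]benzoic acid (not isolated in step 5, isolated in step 6) | C[C@@H](OCc1ccccc1)CC(=O)Cc1cc(OCc2ccccc2)cc(OCc2ccccc2)c1C(=O)O | intermediate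
8 | 6,8-bis(benzyloxy)-3-[(R)-2-(benzyloxy)propyl]-1H-isochromen-1-one | C[C@@H](OCc1ccccc1)CC1=Cc2cc(OCc3ccccc3)cc(OCc3ccccc3)c2C(=O)O1 | intermediate
9 | 1,3-bis(benzyloxy)-5-bromobenzene | Brc1cc(OCc2ccccc2)cc(OCc2ccccc2)c1 | starting material
10 | (R)-2-methyloxirane ((R)-propylene oxide) | C[C@@H]1CO1 | starting material
11 | [3,5-bis(benzyloxy)phenyl]magnesium bromide (not isolated) | Br[Mg]c1cc(OCc2ccccc2)cc(OCc2ccccc2)c1 | intermediate
12 | (R)-1-[3,5-bis(benzyloxy)phenyl]propan-2-ol | C[C@@H](O)Cc1cc(OCc2ccccc2)cc(OCc2ccccc2)c1 | intermediate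
13 | (R)-1-[3,5-bis(benzyloxy)phenyl]propan-2-yl 3-oxobutanoate | CC(=O)CC(=O)O[C@H](C)Cc1cc(OCc2ccccc2)cc(OCc2ccccc2)c1 | intermediate
14 | (R)-1-[3,5-bis(benzyloxy)phenyl]propan-2-yl (S)-3-hydroxybutanoate | C[C@H](O)CC(=O)O[C@H](C)Cc1cc(OCc2ccccc2)cc(OCc2ccccc2)c1 | intermediate
15 | (R)-1-[3,5-bis(benzyloxy)phenyl]propan-2-yl (R)-3-({2,4-bis(benzyloxy)-6-[(R)-4-(benzyloxy)-2-oxopentyl]benzoyl}oxy)butanoate | C[C@H](Cc1cc(OCc2ccccc2)cc(OCc2ccccc2)c1)OC(=O)C[C@@H](C)OC(=O)c1c(OCc2ccccc2)cc(OCc2ccccc2)cc1CC(=O)C[C@@H](C)OCc1ccccc1 | intermediate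
16 | hansforester K, (R)-1-(3,5-dihydroxyphenyl)propan-2-yl (R)-3-({2,4-dihydroxy-6-[(R)-4-hydroxy-2-oxopentyl]benzoyl}oxy)butanoate | C[C@H](Cc1cc(O)cc(O)c1)OC(=O)C[C@@H](C)OC(=O)c1c(O)cc(O)cc1CC(=O)C[C@@H](C)O | target

Total step count: 11
Longest linear sequence: 6 steps (steps 1, 2, 5, 6, 10, 11 from 2,4-dihydroxybenzoic acid; equally steps 3, 4, 5, 6, 10, 11 from methyl (R)-3-hydroxybutanoate)

Steps most likely to fail

Step 5. The keto ylide may be consumed by unproductive carbene decomposition before the rhodacycle captures it, turnover may stall on the electron-rich, ortho-substituted acid, or acid-promoted loss of benzyl alcohol from the β-benzyloxy ketone may occur before the lactone closes. The fallback abandons C–H activation for a lateral lithiation and sets out from 5. Ester 5 is converted with MeNH(OMe)·HCl and iPrMgCl in THF at −20 °C into the Weinreb amide (R)-3-(benzyloxy)-N-methoxy-N-methylbutanamide F1. Commercial methyl 2,4-dihydroxy-6-methylbenzoate is benzylated (BnBr, K2CO3, DMF) to methyl 2,4-bis(benzyloxy)-6-methylbenzoate F2. F2 is deprotonated at its benzylic methyl group with LiN(iPr)2 in THF at −78 °C and the toluate anion is acylated with F1 to give methyl 2,4-bis(benzyloxy)-6-[(R)-4-(benzyloxy)-2-oxopentyl]benzoate F3. Warming F3 with catalytic TsOH in toluene should close the enol lactone with loss of methanol, and the route is rejoined at 8.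

Step 10. The alkoxyphosphonium of the β-hydroxy ester may undergo elimination to the crotonate instead of substitution, and the keto acid may close back to the enol lactone through an acyloxyphosphonium. The fallback uses an alcohol partner that cannot eliminate to a conjugated ester and builds the western ester last; it sets out from 7. Mitsunobu esterification of 7 with commercial (S)-pent-4-en-2-ol (PPh3, DIAD, toluene) should give, with inversion, (R)-pent-4-en-2-yl 2,4-bis(benzyloxy)-6-[(R)-4-(benzyloxy)-2-oxopentyl]benzoate F4. Lemieux–Johnson cleavage (OsO4 cat., NaIO4, 2,6-lutidine, dioxane/H2O) gives (R)-4-oxobutan-2-yl 2,4-bis(benzyloxy)-6-[(R)-4-(benzyloxy)-2-oxopentyl]benzoate F5. Pinnick oxidation (NaClO2, NaH2PO4, 2-methyl-2-butene, tBuOH/H2O) gives (R)-3-({2,4-bis(benzyloxy)-6-[(R)-4-(benzyloxy)-2-oxopentyl]benzoyl}oxy)butanoic acid F6. Steglich esterification of F6 with alcohol 12 (EDC·HCl, DMAP cat., CH2Cl2, 0 °C) rejoins the route at 15.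

Step 6. Excess hydroxide may enolise the freed ketone towards the side chain and expel benzyl oxide (E1cB), and on acidification the keto acid may fall back to the enol lactone. The fallback releases the carboxyl by a neutral metal-catalysed deallylation instead of by hydroxide and sets out from 8. Opening of 8 with one equivalent of sodium allyloxide (NaH, allyl alcohol, THF, 0 °C), in which the alkoxide is consumed as the stabilised benzylic enolate, should give prop-2-en-1-yl 2,4-bis(benzyloxy)-6-[(R)-4-(benzyloxy)-2-oxopentyl]benzoate F7. Deallylation of F7 with Pd(PPh3)4 (zerovalent palladium, catalytic) and morpholine in THF at rt, followed by a pH 4 wash, rejoins the route at 7.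

Further compounds
F1 | step 5 | (R)-3-(benzyloxy)-N-methoxy-N-methylbutanamide | C[C@@H](OCc1ccccc1)CC(=O)N(C)OC
F2 | step 5 | methyl 2,4-bis(benzyloxy)-6-methylbenzoate | COC(=O)c1c(C)cc(OCc2ccccc2)cc1OCc1ccccc1
F3 | step 5 | methyl 2,4-bis(benzyloxy)-6-[(R)-4-(benzyloxy)-2-oxopentyl]benzoate | COC(=O)c1c(OCc2ccccc2)cc(OCc2ccccc2)cc1CC(=O)C[C@@H](C)OCc1ccccc1
F4 | step 10 | (R)-pent-4-en-2-yl 2,4-bis(benzyloxy)-6-[(R)-4-(benzyloxy)-2-oxopentyl]benzoate | C=CC[C@@H](C)OC(=O)c1c(OCc2ccccc2)cc(OCc2ccccc2)cc1CC(=O)C[C@@H](C)OCc1ccccc1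
F5 | step 10 | (R)-4-oxobutan-2-yl 2,4-bis(benzyloxy)-6-[(R)-4-(benzyloxy)-2-oxopentyl]benzoate | O=CC[C@@H](C)OC(=O)c1c(OCc2ccccc2)cc(OCc2ccccc2)cc1CC(=O)C[C@@H](C)OCc1ccccc1
F6 | step 10 | (R)-3-({2,4-bis(benzyloxy)-6-[(R)-4-(benzyloxy)-2-oxopentyl]benzoyl}oxy)butanoic acid | OC(=O)C[C@@H](C)OC(=O)c1c(OCc2ccccc2)cc(OCc2ccccc2)cc1CC(=O)C[C@@H](C)OCc1ccccc1
F7 | step 6 | prop-2-en-1-yl 2,4-bis(benzyloxy)-6-[(R)-4-(benzyloxy)-2-oxopentyl]benzoate | C=CCOC(=O)c1c(OCc2ccccc2)cc(OCc2ccccc2)cc1CC(=O)C[C@@H](C)OCc1ccccc1
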